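**Retrosynthetic overview**

1. Numbering: C1 methyl bridgehead, C2 ketone, C3 methyl carbinol, C4 CH bridgehead, C5 acylated enol carbon, C6 enol C–OH, C7 sorbyl-bearing CH, C8 butenolide-bearing CH, C5′ butenolide quaternary carbon. The strategy rests on the carbocycle C2–C3–C4–C8–C7–C1, with the C3 methyl and a three-carbon group on C7: this is the ring of (R)-carvone, whose enone makes C4 electrophilic.
2. Key disconnection C1–C6: intramolecular Claisen acylation of the C1 ketone enolate by an acetate arm on C4 closes ring C1–C2–C3–C4–C5–C6 onto the carvone ring and gives the bicyclo[2.2.2]octane-2,6-dione.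
3. The precursor comes from (R)-carvone in three steps: α′-methylation, Mukaiyama–Michael addition trans to the isopropenyl group (sets C4), and Rubottom oxidation trans to the arm (sets C3).
4. Late disconnections: sorbyl ketone to C7 acetyl plus crotonaldehyde (aldol condensation); C5 acyl by enolate acylation; C8–C5′ by vinylogous Mukaiyama–Michael addition of a tetronate silyloxyfuran to the C7=C8 enone; the enone from the acetyl group, and that from the isopropenyl group.
5. Ring order: carvone ring (bought), second carbocycle in step 4, butenolide ring made separately from ethyl lactate and attached in step 11.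

Key step: step 4

**Remarks**
- The silyl ether at C3 is tert-butyldimethylsilyl: the Rubottom step delivers it directly by silyl migration, and it survives the later fluoride cleavage of a silyl enol ether.
- The 5-acyl-6-hydroxy unit is drawn as the C6 enol, as in the target SMILES.
- Ethyl lactate is used as the racemate; its stereocentre is erased in step 10. Compound 4 is taken as commercial.
- The methyl-bearing centre of 3, 5 and 7 (core C1) becomes the enolate carbon in step 4, and C7 of 10 and 12 is erased in step 6; one epimer is drawn in each case.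

**Route**

Step 1
Reactants: 1 (R)-carvone
Product: 3 (5R,6S)-2,6-dimethyl-5-(prop-1-en-2-yl)cyclohex-2-en-1-one (trans-6-methylcarvone), via lithium dienolate 2 (not isolated)
Conditions: LiN(iPr)2, THF, −78 °C; MeI, −78 → 0 °C
Reagents that add atoms: iodomethane, CI
Why: Enolate alkylation: kinetic α′-deprotonation gives the cross-conjugated dienolate 2, which should be methylated mainly trans to the neighbouring isopropenyl group; the new centre becomes the enolate carbon of step 4, so its configuration does not matter.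

Step 2
Reactants: 3 (5R,6S)-2,6-dimethyl-5-(prop-1-en-2-yl)cyclohex-2-en-1-one; 4 tert-butyl[(1-methoxyethenyl)oxy]dimethylsilane
Product: 5 methyl 2-[(1S,4S,5R)-3-[(tert-butyldimethylsilyl)oxy]-2,4-dimethyl-5-(prop-1-en-2-yl)cyclohex-2-en-1-yl]acetate
Conditions: (CF3SO2)2NH (3 mol %), CH2Cl2, −78 °C; Et3N quench
Reagents that add atoms: none
Why: Mukaiyama–Michael addition under silyl Lewis acid catalysis: the ketene acetal should attack the β-carbon axially on the half-chair face opposite to the isopropenyl group, as conjugate additions to 5-substituted cyclohexenones do, which sets C4, and silyl transfer traps the enolate regiospecifically as the C2–C3 enol silane.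

Step 3
Reactants: 5 methyl 2-[(1S,4S,5R)-3-[(tert-butyldimethylsilyl)oxy]-2,4-dimethyl-5-(prop-1-en-2-yl)cyclohex-2-en-1-yl]acetate
Product: 7 methyl 2-[(1S,2S,4S,5R)-2-[(tert-butyldimethylsilyl)oxy]-2,4-dimethyl-3-oxo-5-(prop-1-en-2-yl)cyclohexyl]acetate, via silyloxy epoxide 6 (not isolated)
Conditions: 3-ClC6H4CO3H (1.05 equiv), CH2Cl2, −20 → 0 °C
Reagents that add atoms: 3-chloroperoxybenzoic acid, OOC(=O)c1cccc(Cl)c1
Why: Rubottom oxidation: the electron-rich tetrasubstituted enol silane should be epoxidised much faster than the isopropenyl group and on the face opposite to the pseudoaxial C4 arm and the C1 methyl group, and epoxide 6 opens with 1,4-silyl migration to the α-silyloxy ketone, which sets C3 with its oxygen trans to the arm.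

Step 4
Reactants: 7 methyl 2-[(1S,2S,4S,5R)-2-[(tert-butyldimethylsilyl)oxy]-2,4-dimethyl-3-oxo-5-(prop-1-en-2-yl)cyclohexyl]acetate
Product: 10 (1R,3S,4S,7S)-3-[(tert-butyldimethylsilyl)oxy]-1,3-dimethyl-7-(prop-1-en-2-yl)bicyclo[2.2.2]octane-2,6-dione, via potassium ketone enolate 8 (not isolated), via potassium dione enolate 9 (not isolated)
Conditions: KN(SiMe3)2 (2.2 equiv), THF (0.02 M), −78 → 0 °C; AcOH, −78 °C
Reagents that add atoms: none
Why: The base removes the C1 hydrogen, the only α-hydrogen of the C2 ketone, and enolate 8 adds through C1 to the ester carbonyl of the C4 arm; loss of methoxide forms the C1–C6 bond, and the second equivalent of base takes the dione out of the equilibrium as its C5–C6 enolate 9, which protects C6 against retro-Claisen attack by methoxide. The closest known reaction type is the intramolecular Claisen (Dieckmann-type) C-acylation of a cyclohexanone enolate by a 3-carboxymethyl arm to give a bridged 1,3-diketone. Ring C1–C2–C3–C4–C5–C6 closes through a boat by a 6-(enolendo)-exo-trig attack, which also completes ring C1–C7–C8–C4–C5–C6 of the bicyclo[2.2.2]octane. The one new stereocentre, quaternary C1, is fixed by the tether: the arm lies on the ring face opposite to the isopropenyl group and can reach C1 only from that face. The step needs C- over O-acylation and ketone over ester enolisation: O-acylation would give a reversible, strained bridgehead enol lactone, and amine-mediated proton exchange should funnel any ester enolate to the more stable ketone enolate.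

Step 5
Reactants: 10 (1R,3S,4S,7S)-3-[(tert-butyldimethylsilyl)oxy]-1,3-dimethyl-7-(prop-1-en-2-yl)bicyclo[2.2.2]octane-2,6-dione
Product: 12 (1R,3S,4S,7R)-7-acetyl-3-[(tert-butyldimethylsilyl)oxy]-1,3-dimethylbicyclo[2.2.2]octane-2,6-dione, via secondary ozonide 11 (not isolated)
Conditions: O3, CH2Cl2, −78 °C; Me2S, −78 → 23 °C
Reagents that add atoms: ozone, [O-][O+]=O
Why: Ozonolysis with reductive work-up of the only C=C bond in the molecule; the C7 configuration is kept here and erased in step 6.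

Step 6
Reactants: 12 (1R,3S,4S,7R)-7-acetyl-3-[(tert-butyldimethylsilyl)oxy]-1,3-dimethylbicyclo[2.2.2]octane-2,6-dione
Product: 13 (1R,3S,4R)-7-acetyl-3-[(tert-butyldimethylsilyl)oxy]-1,3-dimethylbicyclo[2.2.2]oct-7-ene-2,6-dione
Conditions: 2-iodoxybenzoic acid (IBX, 2.5 equiv), DMSO, 75 °C
Reagents that add atoms: none
Why: IBX dehydrogenation of a ketone through its enol: only the acetyl group can react, toward C8, because C2 has no α-hydrogen and the C6 ketone could only give a bridgehead alkene (Bredt's rule), so the other enolisations are without consequence.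

Step 7
Reactants: 14 ethyl lactate (racemic)
Product: 15 ethyl 2-(propanoyloxy)propanoate
Conditions: EtCOCl, pyridine, 4-(dimethylamino)pyridine (cat.), CH2Cl2, 0 → 23 °C
Reagents that add atoms: propanoyl chloride, CCC(=O)Cl
Why: O-Acylation of a secondary alcohol under nucleophilic catalysis.

Step 8
Reactants: 15 ethyl 2-(propanoyloxy)propanoate
Product: 16 4-hydroxy-3,5-dimethylfuran-2(5H)-one (3,5-dimethyltetronic acid)
Conditions: KOtBu, THF, 0 → 23 °C; 1 M HCl
Reagents that add atoms: none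
Why: Dieckmann condensation of an α-acyloxy ester (propanoate enolate onto the ethyl ester), driven by deprotonation of the acidic tetronic acid.

Step 9
Reactants: 16 4-hydroxy-3,5-dimethylfuran-2(5H)-one
Product: 17 4-methoxy-3,5-dimethylfuran-2(5H)-one
Conditions: Me2SO4, K2CO3, acetone, 23 °C
Reagents that add atoms: dimethyl sulfate, COS(=O)(=O)OC
Why: O-Alkylation of the vinylogous carboxylate at the 4-oxygen by a hard electrophile.

Step 10
Reactants: 17 4-methoxy-3,5-dimethylfuran-2(5H)-one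
Product: 18 tert-butyl[(4-methoxy-3,5-dimethylfuran-2-yl)oxy]dimethylsilane
Conditions: tBuMe2SiOTf, Et3N, CH2Cl2, 0 °C
Reagents that add atoms: tert-butyldimethylsilyl trifluoromethanesulfonate, CC(C)(C)[Si](C)(C)OS(=O)(=O)C(F)(F)F
Why: Soft enolisation (O-silylation of the lactone carbonyl, then loss of the γ-hydrogen) gives the aromatic 2-silyloxyfuran and removes the C5 stereocentre.

Step 11
Reactants: 13 (1R,3S,4R)-7-acetyl-3-[(tert-butyldimethylsilyl)oxy]-1,3-dimethylbicyclo[2.2.2]oct-7-ene-2,6-dione; 18 tert-butyl[(4-methoxy-3,5-dimethylfuran-2-yl)oxy]dimethylsilane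
Product: 19 (1R,3S,4R,8S)-3-[(tert-butyldimethylsilyl)oxy]-7-{1-[(tert-butyldimethylsilyl)oxy]ethylidene}-8-[(2S)-3-methoxy-2,4-dimethyl-5-oxo-2,5-dihydrofuran-2-yl]-1,3-dimethylbicyclo[2.2.2]octane-2,6-dione
Conditions: (CF3SO2)2NH (5 mol %), CH2Cl2, −78 °C; Et3N quench
Reagents that add atoms: none
Why: Vinylogous Mukaiyama–Michael addition: the furan γ-carbon should attack C8 of the activated s-trans enone on the face turned to the C5–C6 bridge, the other face being covered by the C3 silyloxy group (sets C8); C5′ is set in an open transition state with the furan over the enone, its ring oxygen between C7 and C4 and its methyl beside the C8 hydrogen; silyl transfer leaves the acetyl group masked as the C7 enol silane.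

Step 12
Reactants: 20 (E)-hex-4-enoic acid
Product: 22 1-[(E)-hex-4-enoyl]-1H-benzotriazole, via (E)-hex-4-enoyl chloride 21 (not isolated)
Conditions: (COCl)2, HCONMe2 (cat.), CH2Cl2, 0 → 23 °C; then 1H-benzotriazole, Et3N, 0 °C
Reagents that add atoms: 1H-benzotriazole, c1ccc2[nH]nnc2c1
Why: Acid chloride formation under Vilsmeier catalysis and N-acylation of benzotriazole give a stable acyl donor of the kind that acylates ketone enolates on carbon.

Step 13
Reactants: 19 (1R,3S,4R,8S)-3-[(tert-butyldimethylsilyl)oxy]-7-{1-[(tert-butyldimethylsilyl)oxy]ethylidene}-8-[(2S)-3-methoxy-2,4-dimethyl-5-oxo-2,5-dihydrofuran-2-yl]-1,3-dimethylbicyclo[2.2.2]octane-2,6-dione; 22 1-[(E)-hex-4-enoyl]-1H-benzotriazole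
Product: 24 (1R,3S,4S,8S)-3-[(tert-butyldimethylsilyl)oxy]-7-{1-[(tert-butyldimethylsilyl)oxy]ethylidene}-5-[(E)-hex-4-enoyl]-6-hydroxy-8-[(2S)-3-methoxy-2,4-dimethyl-5-oxo-2,5-dihydrofuran-2-yl]-1,3-dimethylbicyclo[2.2.2]oct-5-en-2-one, via lithium enolate 23 (not isolated)
Conditions: LiN(SiMe3)2 (2.2 equiv), THF, −78 °C; 22, −78 → −40 °C; AcOH
Reagents that add atoms: none
Why: Claisen-type C-acylation of a lithium enolate by an N-acylbenzotriazole: C5 is the only enolisable position because the acetyl group is masked as its enol silane and C2 has no α-hydrogen, and the second equivalent of base takes up the more acidic β-diketone.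

Step 14
Reactants: 24 (1R,3S,4S,8S)-3-[(tert-butyldimethylsilyl)oxy]-7-{1-[(tert-butyldimethylsilyl)oxy]ethylidene}-5-[(E)-hex-4-enoyl]-6-hydroxy-8-[(2S)-3-methoxy-2,4-dimethyl-5-oxo-2,5-dihydrofuran-2-yl]-1,3-dimethylbicyclo[2.2.2]oct-5-en-2-one
Product: 26 (1R,3S,4S,7R,8S)-7-acetyl-3-[(tert-butyldimethylsilyl)oxy]-5-[(E)-hex-4-enoyl]-6-hydroxy-8-[(2S)-3-methoxy-2,4-dimethyl-5-oxo-2,5-dihydrofuran-2-yl]-1,3-dimethylbicyclo[2.2.2]oct-5-en-2-one, via C7-epimeric ketone mixture 25 (not isolated)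
Conditions: Bu4NF, AcOH, THF, 0 °C; then DBU (3 equiv), CH2Cl2, 23 °C
Reagents that add atoms: none
Why: Fluoride cleavage of the silyl enol ether (enolate as leaving group) should be much faster than that of the hindered tertiary silyl ether, and base equilibration sets C7 under thermodynamic control with the acetyl group trans to the C8 butenolide, the cis arrangement being eclipsed on the bicyclo[2.2.2]octane.

Step 15
Reactants: 26 (1R,3S,4S,7R,8S)-7-acetyl-3-[(tert-butyldimethylsilyl)oxy]-5-[(E)-hex-4-enoyl]-6-hydroxy-8-[(2S)-3-methoxy-2,4-dimethyl-5-oxo-2,5-dihydrofuran-2-yl]-1,3-dimethylbicyclo[2.2.2]oct-5-en-2-one; 27 (E)-crotonaldehyde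
Product: 30 (1R,3S,4S,7R,8S)-3-[(tert-butyldimethylsilyl)oxy]-7-[(2E,4E)-hexa-2,4-dienoyl]-5-[(E)-hex-4-enoyl]-6-hydroxy-8-[(2S)-3-methoxy-2,4-dimethyl-5-oxo-2,5-dihydrofuran-2-yl]-1,3-dimethylbicyclo[2.2.2]oct-5-en-2-one, via dilithium dianion 28 (not isolated), via aldol adduct 29 (not isolated)
Conditions: LiN(iPr)2 (2.2 equiv), THF, −78 °C; 27, −78 °C; AcOH; then 4-MeC6H4SO3H·H2O (10 mol %), toluene, 40 °C
Reagents that add atoms: none
Why: Directed aldol addition and acid-catalysed dehydration: the first equivalent of base forms the β-diketonate and the second the kinetic methyl enolate (the C7 hydrogen is tertiary and shielded), which adds 1,2 to the enal, and the allylic β-hydroxy ketone 29 loses water to the conjugated (2E,4E)-dienone, the thermodynamic geometry.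

Step 16
Reactants: 30 (1R,3S,4S,7R,8S)-3-[(tert-butyldimethylsilyl)oxy]-7-[(2E,4E)-hexa-2,4-dienoyl]-5-[(E)-hex-4-enoyl]-6-hydroxy-8-[(2S)-3-methoxy-2,4-dimethyl-5-oxo-2,5-dihydrofuran-2-yl]-1,3-dimethylbicyclo[2.2.2]oct-5-en-2-one
Product: 31 (1R,3S,4S,7R,8S)-3-[(tert-butyldimethylsilyl)oxy]-7-[(2E,4E)-hexa-2,4-dienoyl]-5-[(E)-hex-4-enoyl]-6-hydroxy-8-[(2S)-3-hydroxy-2,4-dimethyl-5-oxo-2,5-dihydrofuran-2-yl]-1,3-dimethylbicyclo[2.2.2]oct-5-en-2-one
Conditions: LiCl, DMSO, 70 °C; 1 M HCl work-up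
Reagents that add atoms: none
Why: SN2 O-demethylation of the vinylogous methyl ester by chloride with the tetronate as leaving group, a cleavage known for methyl tetronates; no other group in the molecule is activated in this way.

Step 17
Reactants: 31 (1R,3S,4S,7R,8S)-3-[(tert-butyldimethylsilyl)oxy]-7-[(2E,4E)-hexa-2,4-dienoyl]-5-[(E)-hex-4-enoyl]-6-hydroxy-8-[(2S)-3-hydroxy-2,4-dimethyl-5-oxo-2,5-dihydrofuran-2-yl]-1,3-dimethylbicyclo[2.2.2]oct-5-en-2-one
Product: 32 (1R,3S,4S,7R,8S)-7-[(2E,4E)-hexa-2,4-dienoyl]-5-[(E)-hex-4-enoyl]-3,6-dihydroxy-8-[(2S)-3-hydroxy-2,4-dimethyl-5-oxo-2,5-dihydrofuran-2-yl]-1,3-dimethylbicyclo[2.2.2]oct-5-en-2-one (CNP0539719.2)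
Conditions: HF (48% aq), MeCN, 0 → 23 °C
Reagents that add atoms: none
Why: Fluoride-assisted cleavage of the Si–O bond should free the C3 tertiary alcohol without touching the dienone, the enolised β-diketone or the tetronic acid.

**Compound list**

1 | (R)-carvone | CC1=CC[C@H](CC1=O)C(C)=C | starting material
2 | lithium dienolate of 1 | [Li+].CC1=CC[C@H](C=C1[O-])C(C)=C | intermediate (not isolated)
3 | (5R,6S)-2,6-dimethyl-5-(prop-1-en-2-yl)cyclohex-2-en-1-one | CC(=C)[C@@H]1CC=C(C)C(=O)[C@H]1C | intermediate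
4 | tert-butyl[(1-methoxyethenyl)oxy]dimethylsilane | C=C(OC)O[Si](C)(C)C(C)(C)C | starting material
5 | methyl 2-[(1S,4S,5R)-3-[(tert-butyldimethylsilyl)oxy]-2,4-dimethyl-5-(prop-1-en-2-yl)cyclohex-2-en-1-yl]acetate | CC(=C)[C@@H]1C[C@@H](CC(=O)OC)C(C)=C(O[Si](C)(C)C(C)(C)C)[C@H]1C | intermediate
6 | silyloxy epoxide of 5 (oxirane on C2–C3, oxygen trans to the acetate arm) | CC(=C)[C@@H]1C[C@@H](CC(=O)OC)[C@]2(C)O[C@]2(O[Si](C)(C)C(C)(C)C)[C@H]1C | intermediate (not isolated)
7 | methyl 2-[(1S,2S,4S,5R)-2-[(tert-butyldimethylsilyl)oxy]-2,4-dimethyl-3-oxo-5-(prop-1-en-2-yl)cyclohexyl]acetate | CC(=C)[C@@H]1C[C@@H](CC(=O)OC)[C@](C)(O[Si](C)(C)C(C)(C)C)C(=O)[C@H]1C | intermediate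
8 | potassium C1–C2 enolate of 7 | [K+].CC(=C)[C@@H]1C[C@@H](CC(=O)OC)[C@](C)(O[Si](C)(C)C(C)(C)C)C([O-])=C1C | intermediate (not isolated)
9 | potassium C5–C6 enolate of 10 | [K+].CC(=C)[C@@H]1C[C@H]2C=C([O-])[C@]1(C)C(=O)[C@@]2(C)O[Si](C)(C)C(C)(C)C | intermediate (not isolated)
10 | (1R,3S,4S,7S)-3-[(tert-butyldimethylsilyl)oxy]-1,3-dimethyl-7-(prop-1-en-2-yl)bicyclo[2.2.2]octane-2,6-dione | CC(=C)[C@@H]1C[C@H]2CC(=O)[C@]1(C)C(=O)[C@@]2(C)O[Si](C)(C)C(C)(C)C | intermediate
11 | secondary ozonide (3-methyl-1,2,4-trioxolan-3-yl at C7) of 10 | CC1(OCOO1)[C@@H]2C[C@H]3CC(=O)[C@]2(C)C(=O)[C@@]3(C)O[Si](C)(C)C(C)(C)C | intermediate (not isolated)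
12 | (1R,3S,4S,7R)-7-acetyl-3-[(tert-butyldimethylsilyl)oxy]-1,3-dimethylbicyclo[2.2.2]octane-2,6-dione | CC(=O)[C@@H]1C[C@H]2CC(=O)[C@]1(C)C(=O)[C@@]2(C)O[Si](C)(C)C(C)(C)C | intermediate
13 | (1R,3S,4R)-7-acetyl-3-[(tert-butyldimethylsilyl)oxy]-1,3-dimethylbicyclo[2.2.2]oct-7-ene-2,6-dione | CC(=O)C1=C[C@H]2CC(=O)[C@]1(C)C(=O)[C@@]2(C)O[Si](C)(C)C(C)(C)C | intermediate
14 | ethyl lactate (racemic) | CCOC(=O)C(C)O | starting material
15 | ethyl 2-(propanoyloxy)propanoate | CCOC(=O)C(C)OC(=O)CC | intermediate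
16 | 4-hydroxy-3,5-dimethylfuran-2(5H)-one | CC1OC(=O)C(C)=C1O | intermediate
17 | 4-methoxy-3,5-dimethylfuran-2(5H)-one | COC1=C(C)C(=O)OC1C | intermediate
18 | tert-butyl[(4-methoxy-3,5-dimethylfuran-2-yl)oxy]dimethylsilane | COc1c(C)oc(O[Si](C)(C)C(C)(C)C)c1C | intermediate
19 | (1R,3S,4R,8S)-3-[(tert-butyldimethylsilyl)oxy]-7-{1-[(tert-butyldimethylsilyl)oxy]ethylidene}-8-[(2S)-3-methoxy-2,4-dimethyl-5-oxo-2,5-dihydrofuran-2-yl]-1,3-dimethylbicyclo[2.2.2]octane-2,6-dione (enol ether geometry not fixed; silyloxy group expected on the C1 side) | CC(O[Si](C)(C)C(C)(C)C)=C1[C@@H]([C@]2(C)OC(=O)C(C)=C2OC)[C@H]2CC(=O)[C@]1(C)C(=O)[C@@]2(C)O[Si](C)(C)C(C)(C)C | intermediate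
20 | (E)-hex-4-enoic acid | C/C=C/CCC(=O)O | starting material
21 | (E)-hex-4-enoyl chloride | C/C=C/CCC(=O)Cl | intermediate (not isolated)
22 | 1-[(E)-hex-4-enoyl]-1H-benzotriazole | C/C=C/CCC(=O)n1nnc2ccccc21 | intermediate
23 | lithium C5–C6 enolate of 19 | [Li+].CC(O[Si](C)(C)C(C)(C)C)=C1[C@@H]([C@]2(C)OC(=O)C(C)=C2OC)[C@H]2C=C([O-])[C@]1(C)C(=O)[C@@]2(C)O[Si](C)(C)C(C)(C)C | intermediate (not isolated)
24 | (1R,3S,4S,8S)-3-[(tert-butyldimethylsilyl)oxy]-7-{1-[(tert-butyldimethylsilyl)oxy]ethylidene}-5-[(E)-hex-4-enoyl]-6-hydroxy-8-[(2S)-3-methoxy-2,4-dimethyl-5-oxo-2,5-dihydrofuran-2-yl]-1,3-dimethylbicyclo[2.2.2]oct-5-en-2-one | CC(O[Si](C)(C)C(C)(C)C)=C1[C@@H]([C@]2(C)OC(=O)C(C)=C2OC)[C@H]2C(C(=O)CC/C=C/C)=C(O)[C@]1(C)C(=O)[C@@]2(C)O[Si](C)(C)C(C)(C)C | intermediate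
25 | 7-acetyl ketone from 24 as a mixture of C7 epimers | CC(=O)C1[C@@H]([C@]2(C)OC(=O)C(C)=C2OC)[C@H]2C(C(=O)CC/C=C/C)=C(O)[C@]1(C)C(=O)[C@@]2(C)O[Si](C)(C)C(C)(C)C | intermediate (not isolated)
26 | (1R,3S,4S,7R,8S)-7-acetyl-3-[(tert-butyldimethylsilyl)oxy]-5-[(E)-hex-4-enoyl]-6-hydroxy-8-[(2S)-3-methoxy-2,4-dimethyl-5-oxo-2,5-dihydrofuran-2-yl]-1,3-dimethylbicyclo[2.2.2]oct-5-en-2-one | CC(=O)[C@@H]1[C@@H]([C@]2(C)OC(=O)C(C)=C2OC)[C@H]2C(C(=O)CC/C=C/C)=C(O)[C@]1(C)C(=O)[C@@]2(C)O[Si](C)(C)C(C)(C)C | intermediate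
27 | (E)-crotonaldehyde | C/C=C/C=O | starting material
28 | dilithium dianion of 26 (β-diketonate and methyl ketone enolate) | [Li+].[Li+].C=C([O-])[C@@H]1[C@@H]([C@]2(C)OC(=O)C(C)=C2OC)[C@H]2C(C(=O)CC/C=C/C)=C([O-])[C@]1(C)C(=O)[C@@]2(C)O[Si](C)(C)C(C)(C)C | intermediate (not isolated)
29 | aldol adduct, 7-[(E)-3-hydroxyhex-4-enoyl] analogue of 30 (carbinol epimers) | C/C=C/C(O)CC(=O)[C@@H]1[C@@H]([C@]2(C)OC(=O)C(C)=C2OC)[C@H]2C(C(=O)CC/C=C/C)=C(O)[C@]1(C)C(=O)[C@@]2(C)O[Si](C)(C)C(C)(C)C | intermediate (not isolated)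
30 | (1R,3S,4S,7R,8S)-3-[(tert-butyldimethylsilyl)oxy]-7-[(2E,4E)-hexa-2,4-dienoyl]-5-[(E)-hex-4-enoyl]-6-hydroxy-8-[(2S)-3-methoxy-2,4-dimethyl-5-oxo-2,5-dihydrofuran-2-yl]-1,3-dimethylbicyclo[2.2.2]oct-5-en-2-one | C/C=C/C=C/C(=O)[C@@H]1[C@@H]([C@]2(C)OC(=O)C(C)=C2OC)[C@H]2C(C(=O)CC/C=C/C)=C(O)[C@]1(C)C(=O)[C@@]2(C)O[Si](C)(C)C(C)(C)C | intermediate
31 | (1R,3S,4S,7R,8S)-3-[(tert-butyldimethylsilyl)oxy]-7-[(2E,4E)-hexa-2,4-dienoyl]-5-[(E)-hex-4-enoyl]-6-hydroxy-8-[(2S)-3-hydroxy-2,4-dimethyl-5-oxo-2,5-dihydrofuran-2-yl]-1,3-dimethylbicyclo[2.2.2]oct-5-en-2-one | C/C=C/C=C/C(=O)[C@@H]1[C@@H]([C@]2(C)OC(=O)C(C)=C2O)[C@H]2C(C(=O)CC/C=C/C)=C(O)[C@]1(C)C(=O)[C@@]2(C)O[Si](C)(C)C(C)(C)C | intermediate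
32 | (1R,3S,4S,7R,8S)-7-[(2E,4E)-hexa-2,4-dienoyl]-5-[(E)-hex-4-enoyl]-3,6-dihydroxy-8-[(2S)-3-hydroxy-2,4-dimethyl-5-oxo-2,5-dihydrofuran-2-yl]-1,3-dimethylbicyclo[2.2.2]oct-5-en-2-one (CNP0539719.2) | C/C=C/C=C/C(=O)[C@@H]1[C@@H]([C@]2(C)OC(=O)C(C)=C2O)[C@H]2C(C(=O)CC/C=C/C)=C(O)[C@]1(C)C(=O)[C@@]2(C)O | target

**Step count**

Total: 17 steps. Longest linear sequence: 12 steps (1–6, 11, 13–17); steps 7–10 and 12 make the two side fragments.

**Steps most likely to fail**

Step 11 (vinylogous Mukaiyama–Michael addition). Bond formation between the fully substituted furan carbon and the flanked C8 may be slow, and the relative topicity at C5′ in the open transition state may be poor or wrong. The fallback builds the quaternary centre in two stages and sets out from 13.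
- Commercial 4-hydroxy-3-methylfuran-2(5H)-one F1 is O-methylated (Me2SO4, K2CO3) to 4-methoxy-3-methylfuran-2(5H)-one F2 and silylated (tBuMe2SiOTf, Et3N) to tert-butyl[(4-methoxy-3-methylfuran-2-yl)oxy]dimethylsilane F3.
- The unsubstituted, less hindered C5 of F3 adds to 13 under the conditions of step 11 and gives the C5′–H adduct F4; either C5′ epimer serves.
- LiN(SiMe3)2 then removes the furanone γ-hydrogen of F4, which should be the most acidic C–H because it leaves an aromatic 2-oxidofuran.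
- MeI should alkylate C5′ anti to C7 and its enol silane, in the conformer that holds the C8 hydrogen in the furan plane next to the methoxy group. This leads to the configuration of 19, where the route is rejoined.

Step 6 (dehydrogenation). Enolisation of the acetyl group toward C7 may be sluggish, because the exocyclic enol is pressed against the C1 methyl group, and long heating may lead to over-oxidation. The fallback is a Saegusa–Ito sequence from 12.
- Under equilibrating conditions (Me3SiCl, NaI, Et3N, MeCN) 12 is converted into the bis(trimethylsilyl enol ether) F5, with enol silanes at C5=C6 and at C7=C(OSiMe3)CH3.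
- Pd(OAc)2 in MeCN oxidises the C7 enol silane by β-hydride elimination toward C8.
- The C5–C6 enol silane has only a bridgehead β-hydrogen and returns the ketone on aqueous work-up, so that 13 results.

Step 4 (key Claisen closure). The ring closure may be reversed by methoxide (retro-Claisen opening of the non-enolisable C2/C6 dione), or intermolecular condensation through the ester enolate may compete. The fallback is C-acylation under soft enolisation with an activated acyl donor, so that no alkoxide is formed; it sets out from 7.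
- Ester 7 is saponified (LiOH, THF/H2O) to the carboxylic acid F6.
- F6 is converted (1H-benzotriazole, SOCl2, CH2Cl2) into the N-acylbenzotriazole F7.
- MgBr2·OEt2 and iPr2NEt in CH2Cl2 generate the C1 magnesium enolate reversibly; it is acylated intramolecularly with loss of benzotriazole, and the route is rejoined at 10.

**Further compounds**

F1 | step 11 | 4-hydroxy-3-methylfuran-2(5H)-one | CC1=C(O)COC1=O
F2 | step 11 | 4-methoxy-3-methylfuran-2(5H)-one | COC1=C(C)C(=O)OC1
F3 | step 11 | tert-butyl[(4-methoxy-3-methylfuran-2-yl)oxy]dimethylsilane | COc1coc(O[Si](C)(C)C(C)(C)C)c1C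
F4 | step 11 | C5′–H analogue of 19 (C5′ epimers) | CC(O[Si](C)(C)C(C)(C)C)=C1[C@@H](C2OC(=O)C(C)=C2OC)[C@H]2CC(=O)[C@]1(C)C(=O)[C@@]2(C)O[Si](C)(C)C(C)(C)C
F5 | step 6 | bis(trimethylsilyl enol ether) of 12 (C5=C6–OSiMe3 and C7=C(OSiMe3)CH3) | CC(O[Si](C)(C)C)=C1C[C@H]2C=C(O[Si](C)(C)C)[C@]1(C)C(=O)[C@@]2(C)O[Si](C)(C)C(C)(C)C
F6 | step 4 | 2-[(1S,2S,4S,5R)-2-[(tert-butyldimethylsilyl)oxy]-2,4-dimethyl-3-oxo-5-(prop-1-en-2-yl)cyclohexyl]acetic acid | CC(=C)[C@@H]1C[C@@H](CC(=O)O)[C@](C)(O[Si](C)(C)C(C)(C)C)C(=O)[C@H]1C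
F7 | step 4 | N-acylbenzotriazole of F6 | CC(=C)[C@@H]1C[C@@H](CC(=O)n2nnc3ccccc32)[C@](C)(O[Si](C)(C)C(C)(C)C)C(=O)[C@H]1C
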